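## Analysis of the target

The target is a C25 adduct of a eudesmanolide and a myrcene unit. Ring A (C1–C2–C3–C4–C5–C10) is bridged between C2 and C5 by C2′–C1′ (C2′ on C2, C1′ on C5) into a bicyclo[2.2.2]oct-5-en-2-one, ring B (C5–C6–C7–C8–C9–C10) is fused to it across C5–C10, and ring C is the γ-lactone C6–O–C12(=O)–C11–C7. C1 is a ketone with no enolisable neighbour (C2 is a bridgehead, C10 is quaternary), C3=C4 carries the C15 methyl on C4, and C2′ bears the 6-methylhepta-1,5-dien-2-yl chain (C3′ with its exo-methylene, then C4′–C8′). There are seven stereocentres: the linked bridgeheads C2 and C5; C2′, whose chain lies on the side of the C1–C10 bridge and away from C3=C4; quaternary C10, with the C14 methyl towards the C3=C4 bridge and C9 towards the C1′–C2′ bridge; the axial C6 oxygen, syn to the axial C14 methyl; the equatorial C11 on C7 (cis lactone); and C11, with its C13 methyl on the convex face. Sensitive points are the β,γ-unsaturated ketone, the skipped diene of the side chain (acid, electrophiles, borane, ozone), the lactone α-centre C11 and, in any acetyl precursor of the side chain, the epimerisable C2′. The difficulty is concentrated in the vicinal quaternary carbons C5 and C10, which must carry ring B, and in C6, a carbinol wedged between the bridgehead C5 and C7. The strategy rests on the C6–C7 bond of ring B: C6 sits on C5 at acyl oxidation level and C7 is the β-carbon of the C11(C13)–C12 propionate unit, so this bond is the retron of an acyl radical closing 6-exo onto a 2-methylpent-2-enoate chain held on C10.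

## Retrosynthetic reasoning

**36 ⇒ 33 + 34 (C3′–C4′).** The diene side chain is cut last, at the sp2–sp3 bond next to the exo-methylene. It would not survive the ozonolysis, selenenylation and hydroboration used earlier, so it is carried as an acetyl group masked as a dioxolane (31), freed as methyl ketone 32 and activated as enol triflate 33. The forward coupling with organozinc 35 (from 34) has to make the 1,1-disubstituted alkene without base and without touching the C1 ketone or the lactone.

**31 ⇒ 30 ⇒ 28 (C6–O and the lactone acyl bond).** The lactone is opened to the γ-keto ester 28. Forward, hydride must reach the C6 ketone from the face opposite the axial C14 methyl so that the oxygen becomes axial and closes cis onto C12, and base then equilibrates C11. The C1 ketone is allowed to be reduced with C6 and is restored in 31, which removes any need for selectivity between two hindered ketones.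

**28 ⇒ 27 (C6–C7, ring B).** This cut is made here because it is the only ring B bond that joins an acyl carbon to the β-carbon of an enoate, and because the two chains already sit gauche on C5 and C10. The forward reaction forms ring B and C7 in one step.

**27 ⇒ 26 ⇒ 24 ⇒ 23 (oxidation level of C6).** The selenoester is made last from acid 26. C6 is carried through the route as a 4-methoxybenzyl-protected neopentyl carbinol (23), because an acyl group on C5 would not survive the enolate and hydride steps, and this ether can be removed oxidatively in the presence of the dioxolane.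

**23 ⇒ 21 + 22 (C7=C11) and 21 ⇒ 20 ⇒ 18.** The (E)-enoate is cut at its double bond to aldehyde 21 and ylide 22, and the aldehyde is traced through diol 20 to the allyl group of 18. A four-carbon homoallyl electrophile followed by cross-metathesis would be shorter on paper, but such halides eliminate rather than alkylate a hindered enolate, so the reactive allyl unit is used and lengthened by hydroboration. The oxidation that makes the aldehyde also returns C1 to the ketone.

**18 ⇒ 16 ⇒ 15 ⇒ 13 (C15 and C3=C4).** The C15 methyl and the ring A alkene are derived from a C4 ester: dehydrogenation to enoate 15, reduction to allylic alcohol 16 and deoxygenation. This is the price of using an acrylate for the C3–C4 bridge, and it is paid only after C10 is quaternary, when the ketone can no longer enolise.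

**13 ⇒ 11 + 12 (C10–C9).** Quaternary C10 is cut at its bond to the chain. Forward, the enolate of 11 must be alkylated by 12 on the face away from the endo C4 ester, which is why the alkylation precedes the dehydrogenation.

**11 ⇒ 9 + 10 (C2–C3 and C4–C5).** The bicyclo[2.2.2]octanone is cut into enone 9 and acrylate 10. The forward double Michael addition sets both bridgeheads and places the C2′ substituent on the side of the C1 bridge, the orientation found in the target.

**9 ⇒ 8 ⇒ 3 + 6, 6 ⇒ 4 + 5, 3 ⇒ 2 ⇒ 1.** The C5–C6 bond is made by 1,2-addition of the alkoxymethyl-lithium 7 (from stannane 6) to enone 3 and oxidative transposition of 8. The transposition reverses the ring locants, which is why the (R)-enantiomer 1 leads to the required series. The side-chain acetyl group is generated and masked first (2, 3), while the ring alkene is the only other alkene present.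

## Alternatives that were turned down

**Alternative 1:** The disconnection is at C2–C3 and C4–C5, so that ring A with its bridge is assembled from a carvone-type enone and 10. In the forward key step a lithium amide forms the cross-conjugated dienolate, its α′-carbon adds to the acrylate and the ester enolate closes on the enone β-carbon to give the endo ester A1. In its favour, one step from the chiral pool sets both bridgeheads and the C2′ orientation, the second bond is formed intramolecularly, and the chemistry is cheap. On ring A it is as strong as anything available, and the chosen route uses the same annulation as a supporting step (step 6). Against it as the centre of the plan: it leaves ring B, which must be built across the vicinal quaternary carbons, as well as C6–C7 and the cis lactone, without a defined solution. The ester carbon also arrives at the wrong oxidation level for C15, and C10 is still an epimerisable CH. The chosen strategy pays the same cost for ring A and adds one radical closure that forms C6–C7, ring B and C7 together.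

**Alternative 2:** The disconnection is at C1–C2 and C5–C10, with the ketone bridge as dienophile, tethered as an ester through the C3′ oxygen to a cyclohexa-1,3-diene. Heat or a Lewis acid would give the lactone-bridged bicyclo[2.2.2]octene A2. In its favour, the tether fixes regiochemistry and π-face, C5 and C2′ are set together, and the C3=C4 alkene with its methyl comes out in place. On that last point it is stronger than the chosen route, which spends three steps turning an ester into this alkene. Against it: a β-alkyl enoate must bond to the fully substituted diene terminus C5. In A2, C1 carries a carboxyl carbon instead of oxygen and C10 is a CH, so an oxidative decarboxylation and a methylation next to quaternary C5 are still required. The C3′ carbinol must be reoxidised, and ring B, C6 and the lactone would have to come from a prenyl-type chain by late oxidation. Substituted cyclohexa-1,3-dienes also isomerise and aromatise easily. The step count after the cycloaddition would exceed that of the chosen route, which offers a direct construction of ring B in exchange for the longer ring A sequence.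

**Alternative 3:** The disconnection is at C7–C11. A bromoacetal on an axial C6 oxygen of a ring B cyclohexene would give, under stannane conditions, a C11 radical that adds 5-exo to C7 and furnishes the cis-fused lactol ether A3, which is then oxidised to the lactone. In its favour, the short tether can only close cis to the C6 oxygen, so the ring fusion is guaranteed by geometry. On this point the alternative is stronger than the chosen strategy, which depends on the facial selectivity of a ketone reduction. Against it: ring B, the C7=C8 alkene and the axial C6 carbinol must already exist, so both the vicinal-quaternary ring fusion and the difficult C6 stereocentre have to be solved by other means. Acetal hydrolysis and oxidation are added in the presence of the dioxolane, and C11 is no better controlled. The chosen strategy gives up the geometric guarantee but closes ring B, sets C7 and brings C12 in at the ester level in one step, and is shorter overall.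

Key step: step 17

Remark: the C11 epimers formed in step 17 are carried on together and converge in step 18; 28 and 29 are drawn as the epimer with the configuration of the target.
Remark: names use the locants of the analysis (bridgeheads C2 and C5; bridges C1–C10, C3–C4 and C2′–C1′); PMB is 4-methoxybenzyl; "endo" means syn to the C1–C10 bridge.

## Route

Step 1
Reactants: 1 (R)-carvone
Product: 2 (5R)-5-acetyl-2-methylcyclohex-2-en-1-one
Conditions: O3, CH2Cl2/MeOH, −78 °C; then Me2S, −78 °C → rt
Reagents that add atoms: ozone, [O-][O+]=O
Why: Ozonolysis with reductive work-up; the electron-rich 1,1-disubstituted alkene is cleaved much faster than the conjugated ring alkene, and the neutral work-up leaves C5, now α to the acetyl group, unepimerised.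

Step 2
Reactants: 2 (5R)-5-acetyl-2-methylcyclohex-2-en-1-one
Product: 3 (5R)-2-methyl-5-(2-methyl-1,3-dioxolan-2-yl)cyclohex-2-en-1-one
Conditions: Me3SiOCH2CH2OSiMe3, Me3SiOTf (cat.), CH2Cl2, −78 → −20 °C
Reagents that add atoms: 1,2-bis(trimethylsilyloxy)ethane, C[Si](C)(C)OCCO[Si](C)(C)C
Why: Silyl-triflate-catalysed dioxolane formation; the saturated ketone is ketalised in preference to the enone, and the aprotic low-temperature conditions avoid enolisation of the acetyl group towards C5, the only stereocentre.

Step 3
Reactants: 4 tributyl(iodomethyl)stannane; 5 4-methoxybenzyl alcohol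
Product: 6 tributyl{[(4-methoxybenzyl)oxy]methyl}stannane
Conditions: NaH, THF/DMF, 0 °C → rt
Reagents that add atoms: none
Why: Williamson etherification; the alkoxide of 5 displaces iodide from the primary α-stannyl carbon of 4.

Step 4
Reactants: 6 tributyl{[(4-methoxybenzyl)oxy]methyl}stannane; 3 (5R)-2-methyl-5-(2-methyl-1,3-dioxolan-2-yl)cyclohex-2-en-1-one
Product: 8 (5R)-1-{[(4-methoxybenzyl)oxy]methyl}-2-methyl-5-(2-methyl-1,3-dioxolan-2-yl)cyclohex-2-en-1-ol (C1 epimers), via [(4-methoxybenzyl)oxy]methyllithium 7 (not isolated)
Conditions: n-BuLi, THF, −78 °C; then 3, −78 °C; H2O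
Reagents that add atoms: none
Why: Tin–lithium exchange gives the α-alkoxymethyllithium, which adds 1,2 to the enone carbonyl; the new carbinol centre is destroyed in step 5, so its configuration is immaterial.

Step 5
Reactants: 8 (5R)-1-{[(4-methoxybenzyl)oxy]methyl}-2-methyl-5-(2-methyl-1,3-dioxolan-2-yl)cyclohex-2-en-1-ol
Product: 9 (5S)-3-{[(4-methoxybenzyl)oxy]methyl}-2-methyl-5-(2-methyl-1,3-dioxolan-2-yl)cyclohex-2-en-1-one
Conditions: [C5H5NH][CrO3Cl], 4 Å MS, CH2Cl2, rt
Reagents that add atoms: pyridinium chlorochromate, [O-][Cr](=O)(=O)Cl.c1cc[nH+]cc1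
Why: Babler–Dauben oxidative transposition; the chromate ester of the tertiary allylic alcohol undergoes [3,3] shift and oxidation, which places the future C6 on the enone β-carbon. The ring stereocentre is untouched and only its descriptor changes, because the ring locants are reversed.

Step 6
Reactants: 9 (5S)-3-{[(4-methoxybenzyl)oxy]methyl}-2-methyl-5-(2-methyl-1,3-dioxolan-2-yl)cyclohex-2-en-1-one; 10 methyl acrylate
Product: 11 bicyclo[2.2.2]octanone keto ester (C1 ketone; C10-H/CH3 as both epimers; C5-CH2OPMB; endo C4-CO2Me; C2′-dioxolane syn to C1)
Conditions: LiN(iPr)2, THF, −78 °C; then 10, −78 °C → rt; H2O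
Reagents that add atoms: none
Why: Double Michael bicycloannulation; kinetic α′-deprotonation gives the cross-conjugated dienolate, which adds to 10 on the face opposite the dioxolane substituent, and the ester enolate closes on the β-carbon. This fixes C2, C5 and the C2′ orientation, and the chelated closure is expected to give the endo ester; C10 is reset in step 7.

Step 7
Reactants: 11 bicyclo[2.2.2]octanone keto ester; 12 allyl iodide
Product: 13 C10-allyl keto ester (C14 methyl towards the C3–C4 bridge; allyl towards the C1′–C2′ bridge)
Conditions: KN(SiMe3)2, THF, −78 → −40 °C; then 12, DMPU, −78 → 0 °C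
Reagents that add atoms: none
Why: Ketone enolate C-alkylation; the base removes the C10 proton (the ester α-proton is about five pKa units less acidic and C2 is a bridgehead), and the allylic iodide enters from the C1′ side, opposite the endo C4 ester, which sets quaternary C10.

Step 8
Reactants: 13 C10-allyl keto ester
Product: 15 bicyclo[2.2.2]octene enoate (C3=C4-CO2Me), via C4-phenylselanyl ester 14 (not isolated)
Conditions: LiN(iPr)2, THF, −78 °C; PhSeBr, −78 °C; then 30% H2O2, pyridine, CH2Cl2, 0 °C → rt
Reagents that add atoms: none
Why: Ester enolate selenenylation and selenoxide syn-elimination; the ketone has no enolisable proton after step 7, so only C4 is deprotonated, and elimination can only use a C3 hydrogen because C5 is quaternary.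

Step 9
Reactants: 15 bicyclo[2.2.2]octene enoate
Product: 16 diol (C15 allylic alcohol; C1 carbinol of undefined configuration)
Conditions: iBu2AlH (5 equiv), CH2Cl2, −78 → −20 °C; aq. KNaC4H4O6
Reagents that add atoms: none
Why: Hydride reduction; the conjugated ester is reduced 1,2 to the allylic alcohol and the hindered C1 ketone is deliberately reduced as well, so that one defined diol results. C1 is reoxidised in step 12, and the low temperature spares the dioxolane.

Step 10
Reactants: 16 diol
Product: 18 C4-methyl alkene with free C1 alcohol, via allylic mesylate 17 (not isolated)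
Conditions: MsCl, Et3N, CH2Cl2, −40 °C; then LiEt3BH, THF, 0 °C → rt
Reagents that add atoms: none
Why: Selective sulfonylation of the primary allylic alcohol over the hindered secondary C1 alcohol, then SN2 hydride displacement, which is expected at the primary carbon rather than in the SN2′ sense; the former ester carbon becomes the C15 methyl.

Step 11
Reactants: 18 C4-methyl alkene with free C1 alcohol
Product: 20 C7,C1-diol, via B-alkyl-9-borabicyclo[3.3.1]nonane 19 (not isolated)
Conditions: 9-BBN-H, THF, 0 °C → rt; then NaOH, H2O2, 0 °C → rt
Reagents that add atoms: hydrogen peroxide, OO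
Why: Hydroboration–oxidation; the borane adds anti-Markovnikov to the monosubstituted allyl alkene much faster than to the hindered trisubstituted C3=C4 alkene, and oxidation gives the C7 primary alcohol.

Step 12
Reactants: 20 C7,C1-diol
Product: 21 C1-keto C7-aldehyde
Conditions: Dess–Martin periodinane, NaHCO3, CH2Cl2, rt
Reagents that add atoms: none
Why: Dess–Martin oxidation of both alcohols; the primary alcohol stops at the aldehyde and the C1 carbinol returns to the ketone, while the buffer protects the dioxolane.

Step 13
Reactants: 21 C1-keto C7-aldehyde; 22 methyl 2-(triphenylphosphoranylidene)propanoate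
Product: 23 methyl (E)-2-methylpent-2-enoate PMB ether
Conditions: CH2Cl2, rt → 40 °C
Reagents that add atoms: none
Why: Wittig olefination with a stabilised α-methyl ylide; it reacts only with the unhindered aldehyde, not with the flanked C1 ketone, and is E-selective as is usual for such ylides.

Step 14
Reactants: 23 methyl (E)-2-methylpent-2-enoate PMB ether
Product: 24 C6 primary alcohol
Conditions: DDQ, CH2Cl2/pH 7 buffer, 0 °C → rt
Reagents that add atoms: none
Why: Oxidative cleavage of the 4-methoxybenzyl ether; the buffered conditions leave the dioxolane, the enoate and the ring alkene intact.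

Step 15
Reactants: 24 C6 primary alcohol
Product: 26 C6 carboxylic acid, via C6 aldehyde 25 (not isolated)
Conditions: Dess–Martin periodinane, NaHCO3, CH2Cl2, rt; then NaClO2, NaH2PO4, 2-methylbut-2-ene, t-BuOH/H2O, rt
Reagents that add atoms: sodium chlorite, [Na+].[O-]Cl=O
Why: Dess–Martin oxidation to the non-enolisable neopentyl aldehyde, then Pinnick oxidation; the alkene scavenger protects C3=C4 and the enoate from hypochlorite, and the phosphate buffer is mild enough for the dioxolane.

Step 16
Reactants: 26 C6 carboxylic acid
Product: 27 Se-phenyl C6 selenoester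
Conditions: (PhSe)2, Bu3P, CH2Cl2, rt
Reagents that add atoms: diphenyl diselenide, c1ccccc1[Se][Se]c1ccccc1
Why: Phosphine-mediated selenoesterification; the acid is activated as an acyloxyphosphonium ion and attacked by phenylselenolate under neutral conditions, which suit the hindered acid and the dioxolane.

Step 17
Reactants: 27 Se-phenyl C6 selenoester
Product: 28 tricyclic C1,C6-diketone C12 methyl ester
Conditions: Bu3SnH, AIBN (syringe pump), benzene (0.01 M), 80 °C
Reagents that add atoms: none
Why: The stannyl radical abstracts the phenylselanyl group to give the C6 acyl radical, which adds to C7 of the (E)-enoate, and the tertiary α-ester radical at C11 then takes hydrogen from Bu3SnH and carries the chain. The closest known reaction type is the stannane-mediated cyclisation of selenoester-derived acyl radicals onto α,β-unsaturated esters. Ring B is closed in the 6-exo-trig mode, the nucleophilic acyl radical attacking the electron-poor β-carbon rather than C11 (7-endo). C7 is set by the substrate: in the chair-like transition state imposed by the fixed gauche arrangement of C6 and C9 on C5–C10, the C11 terminus lies pseudo-equatorial, away from the axial C1′ methylene on C5, and because C7 is α to the new ketone any axial epimer can be equilibrated to the same isomer. C11 is formed by hydrogen transfer to an acyclic radical and is not controlled; both epimers go on to step 18. The step needs cyclisation to outrun direct reduction and decarbonylation: slow addition at high dilution handles the former, and the latter would give a pyramidal bridgehead radical with no allylic stabilisation from C3=C4, so it should be slow. The two quaternary carbons hold the reacting chains close, and C3=C4 is too near the radical for any competing ring closure.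

Step 18
Reactants: 28 tricyclic C1,C6-diketone C12 methyl ester
Product: 30 C1-hydroxy cis-lactone ketal (C1 carbinol of undefined configuration), via dihydroxy ester 29 (not isolated)
Conditions: NaBH4, MeOH/THF, 0 °C → rt; then NaOMe, MeOH, 50 °C; aq. NH4Cl
Reagents that add atoms: none
Why: Hydride reduction, then base-mediated lactonisation and equilibration; hydride is expected to reach the C6 ketone from the face opposite the syn-axial C14 methyl, giving the axial alcohol, which closes with the C12 ester to the cis-fused γ-lactone. Methoxide then equilibrates C11 through the lactone enolate to the epimer with the C13 methyl on the convex face, anti to C8. Any C1 ketone that is reduced is restored in step 19.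

Step 19
Reactants: 30 C1-hydroxy cis-lactone ketal
Product: 31 C1-keto cis-lactone ketal
Conditions: Dess–Martin periodinane, NaHCO3, CH2Cl2, rt
Reagents that add atoms: none
Why: Dess–Martin oxidation of the only free hydroxyl returns the non-enolisable C1 ketone; the lactone and the dioxolane are inert.

Step 20
Reactants: 31 C1-keto cis-lactone ketal
Product: 32 C3′ methyl ketone
Conditions: PPTS, acetone/H2O, 50 °C
Reagents that add atoms: water, O
Why: Mild acid-catalysed ketal hydrolysis; the weak acid should neither enolise the acetyl group towards C2′ nor isomerise the β,γ-unsaturated ketone.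

Step 21
Reactants: 32 C3′ methyl ketone
Product: 33 C3′ enol triflate
Conditions: KN(SiMe3)2, THF, −78 °C; then N-(5-chloropyridin-2-yl)bis(trifluoromethanesulfonyl)imide, −78 °C
Reagents that add atoms: N-(5-chloropyridin-2-yl)bis(trifluoromethanesulfonyl)imide, O=S(=O)(N(c1ccc(Cl)cn1)S(=O)(=O)C(F)(F)F)C(F)(F)F
Why: Kinetic enol triflate formation; the bulky amide removes a methyl proton of the acetyl group faster than the hindered C2′ methine or the tertiary lactone α-proton, and immediate O-sulfonylation keeps C2′ intact and leaves little time for aldol addition to the flanked C1 ketone.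

Step 22
Reactants: 33 C3′ enol triflate; 34 5-bromo-2-methylpent-2-ene
Product: 36 CNP0385704.2, via (4-methylpent-3-en-1-yl)zinc bromide 35 (not isolated)
Conditions: 34, Zn dust, I2 (5 mol%), DMA, 70 °C; then 33, Pd(dppf)Cl2 (5 mol%), THF, 50 °C
Reagents that add atoms: none
Why: Negishi cross-coupling; zinc inserts into the primary bromide and the palladium catalyst joins the alkylzinc to the alkenyl triflate, the wide-bite-angle ligand suppressing β-hydride elimination. Organozincs tolerate the ketone and the lactone, and no base is present that could epimerise C2′.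

## Compound list

1 | (R)-carvone | CC1=CC[C@H](CC1=O)C(C)=C | starting material
2 | (5R)-5-acetyl-2-methylcyclohex-2-en-1-one | CC1=CC[C@H](CC1=O)C(C)=O | intermediate
3 | (5R)-2-methyl-5-(2-methyl-1,3-dioxolan-2-yl)cyclohex-2-en-1-one | CC1=CC[C@H](CC1=O)C2(C)OCCO2 | intermediate
4 | tributyl(iodomethyl)stannane | CCCC[Sn](CCCC)(CCCC)CI | starting material
5 | 4-methoxybenzyl alcohol | COc1ccc(CO)cc1 | starting material
6 | tributyl{[(4-methoxybenzyl)oxy]methyl}stannane | CCCC[Sn](CCCC)(CCCC)COCc1ccc(OC)cc1 | intermediate
7 | [(4-methoxybenzyl)oxy]methyllithium | [Li]COCc1ccc(OC)cc1 | intermediate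
8 | (5R)-1-{[(4-methoxybenzyl)oxy]methyl}-2-methyl-5-(2-methyl-1,3-dioxolan-2-yl)cyclohex-2-en-1-ol, C1 epimers | CC1=CC[C@H](CC1(O)COCc2ccc(OC)cc2)C3(C)OCCO3 | intermediate
9 | (5S)-3-{[(4-methoxybenzyl)oxy]methyl}-2-methyl-5-(2-methyl-1,3-dioxolan-2-yl)cyclohex-2-en-1-one | CC1(OCCO1)[C@@H]2CC(=O)C(C)=C(COCc3ccc(OC)cc3)C2 | intermediate
10 | methyl acrylate | C=CC(=O)OC | starting material
11 | bicyclo[2.2.2]octanone keto ester: C1 ketone, C10-H/CH3 (both epimers), C5-CH2OPMB, endo C4-CO2Me, C2′-(2-methyl-1,3-dioxolan-2-yl) syn to C1 | CC1(OCCO1)[C@H]2C[C@]3(COCc4ccc(OC)cc4)[C@@H](C(=O)OC)C[C@H]2C(=O)C3C | intermediate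
12 | allyl iodide (3-iodoprop-1-ene) | C=CCI | starting material
13 | C10-allyl keto ester: as 11, with quaternary C10 (methyl towards C3–C4, allyl towards C1′–C2′) | CC1(OCCO1)[C@H]2C[C@]3(COCc4ccc(OC)cc4)[C@@H](C(=O)OC)C[C@H]2C(=O)[C@]3(C)CC=C | intermediate
14 | C4-phenylselanyl ester of 13 (C4 configuration undefined) | CC1(OCCO1)[C@H]2C[C@]3(COCc4ccc(OC)cc4)C([Se]c5ccccc5)(C(=O)OC)C[C@H]2C(=O)[C@]3(C)CC=C | intermediate
15 | bicyclo[2.2.2]octene enoate: C3=C4 with CO2Me on C4 | CC1(OCCO1)[C@H]2C[C@]3(COCc4ccc(OC)cc4)C(C(=O)OC)=C[C@H]2C(=O)[C@]3(C)CC=C | intermediate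
16 | diol: C4-CH2OH (C15) and C1-OH (configuration undefined) | CC1(OCCO1)[C@H]2C[C@]3(COCc4ccc(OC)cc4)C(CO)=C[C@H]2C(O)[C@]3(C)CC=C | intermediate
17 | C15 allylic mesylate of 16 | CC1(OCCO1)[C@H]2C[C@]3(COCc4ccc(OC)cc4)C(COS(C)(=O)=O)=C[C@H]2C(O)[C@]3(C)CC=C | intermediate
18 | C4-methyl alkene with C1-OH (configuration undefined) and C10-allyl | CC1(OCCO1)[C@H]2C[C@]3(COCc4ccc(OC)cc4)C(C)=C[C@H]2C(O)[C@]3(C)CC=C | intermediate
19 | B-alkyl-9-borabicyclo[3.3.1]nonane at C7 of 18 | CC1(OCCO1)[C@H]2C[C@]3(COCc4ccc(OC)cc4)C(C)=C[C@H]2C(O)[C@]3(C)CCCB5C6CCCC5CCC6 | intermediate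
20 | C7,C1-diol (C10-CH2CH2CH2OH; C1-OH undefined) | CC1(OCCO1)[C@H]2C[C@]3(COCc4ccc(OC)cc4)C(C)=C[C@H]2C(O)[C@]3(C)CCCO | intermediate
21 | C1-keto C7-aldehyde | CC1(OCCO1)[C@H]2C[C@]3(COCc4ccc(OC)cc4)C(C)=C[C@H]2C(=O)[C@]3(C)CCC=O | intermediate
22 | methyl 2-(triphenylphosphoranylidene)propanoate | COC(=O)C(C)=P(c1ccccc1)(c1ccccc1)c1ccccc1 | starting material
23 | methyl (E)-2-methylpent-2-enoate on C10, C5-CH2OPMB | CC1(OCCO1)[C@H]2C[C@]3(COCc4ccc(OC)cc4)C(C)=C[C@H]2C(=O)[C@]3(C)CC/C=C(\C)C(=O)OC | intermediate
24 | C6 primary alcohol (C5-CH2OH) | CC1(OCCO1)[C@H]2C[C@]3(CO)C(C)=C[C@H]2C(=O)[C@]3(C)CC/C=C(\C)C(=O)OC | intermediate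
25 | C6 aldehyde (C5-CHO) | CC1(OCCO1)[C@H]2C[C@]3(C=O)C(C)=C[C@H]2C(=O)[C@]3(C)CC/C=C(\C)C(=O)OC | intermediate
26 | C6 carboxylic acid (C5-CO2H) | CC1(OCCO1)[C@H]2C[C@]3(C(=O)O)C(C)=C[C@H]2C(=O)[C@]3(C)CC/C=C(\C)C(=O)OC | intermediate
27 | Se-phenyl C6 selenoester (key precursor) | CC1(OCCO1)[C@H]2C[C@]3(C(=O)[Se]c4ccccc4)C(C)=C[C@H]2C(=O)[C@]3(C)CC/C=C(\C)C(=O)OC | intermediate
28 | tricyclic C1,C6-diketone with equatorial C7-CH(CH3)CO2Me (key product; drawn C11 epimer plus its C11 epimer) | CC1(OCCO1)[C@H]2C[C@]34C(C)=C[C@H]2C(=O)[C@]3(C)CC[C@@H]([C@H](C)C(=O)OC)C4=O | intermediate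
29 | dihydroxy ester: axial C6-OH, C1-OH (undefined), drawn C11 epimer plus its C11 epimer | CC1(OCCO1)[C@H]2C[C@]34C(C)=C[C@H]2C(O)[C@]3(C)CC[C@@H]([C@H](C)C(=O)OC)[C@H]4O | intermediate
30 | C1-hydroxy cis-lactone ketal (C1-OH undefined; C11 as in target) | CC4(OCCO4)[C@H]1C[C@]23C(C)=C[C@H]1C(O)[C@]2(C)CC[C@H]1[C@H](C)C(=O)O[C@H]13 | intermediate
31 | C1-keto cis-lactone ketal | CC4(OCCO4)[C@H]1C[C@]23C(C)=C[C@H]1C(=O)[C@]2(C)CC[C@H]1[C@H](C)C(=O)O[C@H]13 | intermediate
32 | C3′ methyl ketone (C2′-acetyl keto lactone) | CC(=O)[C@H]1C[C@]23C(C)=C[C@H]1C(=O)[C@]2(C)CC[C@H]1[C@H](C)C(=O)O[C@H]13 | intermediate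
33 | C3′ enol triflate (C2′-[1-(trifluoromethanesulfonyloxy)vinyl]) | C=C(OS(=O)(=O)C(F)(F)F)[C@H]1C[C@]23C(C)=C[C@H]1C(=O)[C@]2(C)CC[C@H]1[C@H](C)C(=O)O[C@H]13 | intermediate
34 | 5-bromo-2-methylpent-2-ene | CC(C)=CCCBr | starting material
35 | (4-methylpent-3-en-1-yl)zinc bromide | CC(C)=CCC[Zn]Br | intermediate
36 | CNP0385704.2 | C=C(CCC=C(C)C)[C@H]1C[C@]23C(C)=C[C@H]1C(=O)[C@]2(C)CC[C@H]1[C@H](C)C(=O)O[C@H]13 | target

## Step count and least certain steps

Total: 22 steps. Longest linear sequence: 21 steps from 1 (steps 1, 2 and 4–22); step 3 is a one-step side branch.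

**Step 17 (key step).** The acyl radical may take hydrogen before it cyclises, may lose carbon monoxide, or may close 7-endo; the hindered environment slows every productive collision. Fallback: the same C6–C7 bond is formed by polarity-reversed ionic chemistry. Aldehyde 25, taken before the chlorite stage of step 15, is treated with 3-benzyl-5-(2-hydroxyethyl)-4-methylthiazolium chloride and Et3N in i-PrOH at 80 °C, and the intramolecular Stetter reaction adds the acyl-anion equivalent 6-exo to C7 to give 28. This path sets out from 25, comes back at 28 and makes no new compound (entry F0).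

**Step 6.** The second Michael closure onto the fully substituted β-carbon may stall at the open-chain adduct, or the acrylate may oligomerise. Fallback from 9: LiN(iPr)2 and t-BuMe2SiCl/DMPU give the cross-conjugated silyloxy diene F1. Thermal Diels–Alder reaction with 10 (toluene, 140 °C, sealed tube) gives the bicyclic silyl enol ether F2, with the ester para to the silyloxy group and endo. Bu4NF/AcOH then cleaves the enol ether and the route is rejoined at 11.

**Step 7.** C-alkylation at a carbon flanked by quaternary C5 may be slow, so that O-alkylation or loss of facial control intervenes. Fallback from 11: the potassium enolate is trapped on oxygen with allyl chloroformate to give the allyl enol carbonate F3, and Pd(PPh3)4 (zerovalent palladium) in THF effects decarboxylative Tsuji allylation through the π-allyl/enolate ion pair, which returns to the route at 13.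

**Step 18.** Both faces of the C6 ketone are flanked, so hydride delivery may show poor facial selectivity, or reduction may be sluggish. Fallback from 28, which sets the C6 oxygen by trans-diaxial opening instead of hydride attack: KN(SiMe3)2 and PhNTf2 give the C6 enol triflate F4. Pd(OAc)2/PPh3 with HCO2H and Bu3N reduces it to the C6=C7 alkene ester F5, and Me3SnOH in 1,2-dichloroethane gives the β,γ-unsaturated acid F6. Iodine in MeCN under equilibrating conditions gives the γ-iodolactone F7, with axial oxygen on C6 and axial iodine on C7. Bu3SnH/AIBN removes the iodine, and only the cis ring fusion is geometrically possible. NaOMe in MeOH equilibrates C11, and the route is rejoined at 31.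

**Step 21.** Regiocontrol of the enolisation may be lost, or the methyl ketone enolate may add to the nearby C1 ketone in an aldol reaction. Fallback from 30, which keeps C1 as a protected carbinol until the end: t-BuMe2SiOTf/2,6-lutidine gives the silyl ether F8 and PPTS in aqueous acetone gives the methyl ketone F9. KN(SiMe3)2 and the pyridyl triflimide give the enol triflate F10, and Negishi coupling with 35 gives the diene silyl ether F11. Bu4NF frees the C1 alcohol F12, and Dess–Martin oxidation returns to the route at 36.

## Further compounds

F0 | step 17 | none | none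
F1 | step 6 | tert-butyldimethylsilyl dienol ether of 9 (cross-conjugated 2-silyloxy diene) | CC1(OCCO1)[C@@H]2C=C(O[Si](C)(C)C(C)(C)C)C(C)=C(COCc3ccc(OC)cc3)C2
F2 | step 6 | bicyclic silyl enol ether (C1=C10 tert-butyldimethylsilyl enol ether of 11) | CC1(OCCO1)[C@H]2C[C@]3(COCc4ccc(OC)cc4)[C@@H](C(=O)OC)C[C@H]2C(O[Si](C)(C)C(C)(C)C)=C3C
F3 | step 7 | allyl enol carbonate of 11 (C1=C10) | CC1(OCCO1)[C@H]2C[C@]3(COCc4ccc(OC)cc4)[C@@H](C(=O)OC)C[C@H]2C(OC(=O)OCC=C)=C3C
F4 | step 18 | C6 enol triflate of 28 (C6=C7) | CC1(OCCO1)[C@H]2C[C@]34C(C)=C[C@H]2C(=O)[C@]3(C)CCC(C(C)C(=O)OC)=C4OS(=O)(=O)C(F)(F)F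
F5 | step 18 | C6=C7 alkene methyl ester | CC1(OCCO1)[C@H]2C[C@]34C(C)=C[C@H]2C(=O)[C@]3(C)CCC(C(C)C(=O)OC)=C4
F6 | step 18 | C6=C7 alkene carboxylic acid | CC1(OCCO1)[C@H]2C[C@]34C(C)=C[C@H]2C(=O)[C@]3(C)CCC(C(C)C(=O)O)=C4
F7 | step 18 | C7-iodo cis-lactone (axial C6–O, axial C7–I) | CC1(OCCO1)[C@H]2C[C@]34C(C)=C[C@H]2C(=O)[C@]3(C)CC[C@@]5(I)C(C)C(=O)O[C@H]54
F8 | step 21 | C1 tert-butyldimethylsilyl ether of 30 | CC4(OCCO4)[C@H]1C[C@]23C(C)=C[C@H]1C(O[Si](C)(C)C(C)(C)C)[C@]2(C)CC[C@H]1[C@H](C)C(=O)O[C@H]13
F9 | step 21 | C1-silyloxy C3′ methyl ketone | CC(=O)[C@H]1C[C@]23C(C)=C[C@H]1C(O[Si](C)(C)C(C)(C)C)[C@]2(C)CC[C@H]1[C@H](C)C(=O)O[C@H]13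
F10 | step 21 | C1-silyloxy C3′ enol triflate | C=C(OS(=O)(=O)C(F)(F)F)[C@H]1C[C@]23C(C)=C[C@H]1C(O[Si](C)(C)C(C)(C)C)[C@]2(C)CC[C@H]1[C@H](C)C(=O)O[C@H]13
F11 | step 21 | C1-silyloxy diene (silyl ether of the C1-dihydro target) | C=C(CCC=C(C)C)[C@H]1C[C@]23C(C)=C[C@H]1C(O[Si](C)(C)C(C)(C)C)[C@]2(C)CC[C@H]1[C@H](C)C(=O)O[C@H]13
F12 | step 21 | C1-dihydro target (C1 alcohol) | C=C(CCC=C(C)C)[C@H]1C[C@]23C(C)=C[C@H]1C(O)[C@]2(C)CC[C@H]1[C@H](C)C(=O)O[C@H]13
A1 | alternative 1 | bicyclo[2.2.2]octanone endo ester with C5-CH2OCH2OCH3 and C2′-isopropenyl | CC(=C)[C@H]1C[C@]2(COCOC)[C@@H](C(=O)OC)C[C@H]1C(=O)[C@@H]2C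
A2 | alternative 2 | lactone-bridged bicyclo[2.2.2]octene (δ-lactone from the C1 carboxyl to the C3′ oxygen; C10-H with 4-methylpent-3-enyl; C5-CH2OCH2OCH3) | C[C@H]1OC(=O)[C@@H]2[C@@H](CCC=C(C)C)[C@]3(COCOC)C[C@H]1[C@H]2C=C3C
A3 | alternative 3 | cis-fused C12 ethyl lactol ether of the ring B closed ketal | CC1(OCCO1)[C@H]2C[C@]34C(C)=C[C@H]2C(=O)[C@]3(C)CC[C@H]5[C@H](C)[C@H](OCC)O[C@@H]45
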